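**Assumption:** the target is the (2S)-flavanone as drawn (I confirmed C2 = S from the SMILES). 7-Hydroxychromone, 3-chloro-3-methylbut-1-yne and (R)-t-BuPyOx are taken as catalogue chemicals.

## Retrosynthetic overview

1. Sophoranone ⇐ bis-TBS ether by buffered global desilylation.
2. Key disconnection, C2–C1′ (not the chalcone/oxa-Michael route): enantioselective Pd(II)/PyOx conjugate addition of a fully prenylated arylboronic acid to a prenylated chromone. This joins the two halves and sets C2 in one step.
3. Chromone half ⇐ 7-hydroxychromone via the 1,1-dimethylallyl ether and aromatic Claisen rearrangement to C8.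
4. Aryl half ⇐ 4-bromophenol via one-pot o,o′-di-C-prenylation, silylation and Br → B(OH)2.
5. Ring order: no ring is built. The benzopyranone is bought as the chromone and becomes the chromanone in the key step.

## Route

**Step 1**
Reactants: 1 (7-hydroxy-4H-chromen-4-one); 2 (3-chloro-3-methylbut-1-yne)
Product: 3, 7-[(2-methylbut-3-yn-2-yl)oxy]-4H-chromen-4-one
Conditions: DBU, CuCl2 (cat.), MeCN, 0 °C → rt
Reagents that add atoms: 2, 3-chloro-3-methylbut-1-yne, C#CC(C)(C)Cl
Why: Cu-catalysed propargylic substitution (copper-acetylide/allenylidene pathway) of the tertiary propargyl chloride by the acidic 7-phenoxide, the standard way to make aryl 1,1-dimethylpropargyl ethers.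

**Step 2**
Reactants: 3
Product: 4, 7-[(2-methylbut-3-en-2-yl)oxy]-4H-chromen-4-one
Conditions: H2 (1 atm), Lindlar catalyst, quinoline, EtOAc, rt, stopped at 1 equiv H2
Reagents that add atoms: none
Why: Lindlar semi-hydrogenation takes the terminal alkyne to the vinyl group and leaves the conjugated chromone C2=C3 bond and the aryl ether untouched.

**Step 3**
Reactants: 4
Product: 5, 7-hydroxy-8-(3-methylbut-2-en-1-yl)-4H-chromen-4-one
Conditions: PhNEt2, 130 °C, 2–3 h (stop at full conversion)
Reagents that add atoms: none
Why: Aromatic Claisen [3,3] rearrangement inverts the 1,1-dimethylallyl unit into a linear prenyl group, and it goes to C8 rather than C6 because of the higher C7–C8 double-bond character in benzopyranones (as for 7-allyloxychromones and coumarins).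

**Step 4**
Reactants: 5; 6 (tert-butyldimethylsilyl chloride)
Product: 7, 7-[(tert-butyldimethylsilyl)oxy]-8-(3-methylbut-2-en-1-yl)-4H-chromen-4-one
Conditions: TBSCl, imidazole, DMF, rt
Reagents that add atoms: 6, TBSCl, CC(C)(C)[Si](C)(C)Cl
Why: Standard phenol silylation; it masks the acidic vinylogous-acid OH so the chromone stays neutral, soluble and electrophilic in the Pd step.

**Step 5**
Reactants: 8 (4-bromophenol); 9 (prenyl bromide, 1-bromo-3-methylbut-2-ene)
Product: 10, 4-bromo-2,6-bis(3-methylbut-2-en-1-yl)phenol
Conditions: NaH (2.2 equiv), prenyl bromide (2.2 equiv, two charges), toluene, 0 °C → rt; mono-prenyl by-product recycled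
Reagents that add atoms: 9, prenyl bromide, CC(C)=CCBr
Why: Ortho-selective C-alkylation of a sodium phenoxide tight ion pair in a non-polar solvent, then re-aromatisation; para is blocked by Br, so the second equivalent gives the o,o′-diprenyl phenol.

**Step 6**
Reactants: 10; 6 (TBSCl)
Product: 11, (4-bromo-2,6-bis(3-methylbut-2-en-1-yl)phenoxy)(tert-butyl)dimethylsilane
Conditions: TBSCl, imidazole, DMAP (cat.), DMF, 50 °C
Reagents that add atoms: 6, TBSCl, CC(C)(C)[Si](C)(C)Cl
Why: Silylation of a 2,6-dialkylphenol (flanked only by CH2 groups) proceeds with mild heating and removes the acidic OH before lithiation.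

**Step 7**
Reactants: 11; 12 (triisopropyl borate); 13 (water, work-up)
Product: 14, {4-[(tert-butyldimethylsilyl)oxy]-3,5-bis(3-methylbut-2-en-1-yl)phenyl}boronic acid
Conditions: B(OiPr)3 (1.5 equiv) then n-BuLi (1.1 equiv), THF, −78 °C → 0 °C (in-situ quench); sat. aq NH4Cl
Reagents that add atoms: 12, triisopropyl borate, CC(C)OB(OC(C)C)OC(C)C; 13, water, O
Why: Br–Li exchange at −78 °C outpaces benzylic/allylic deprotonation, the aryllithium is trapped at once by the borate, and mild hydrolysis gives the boronic acid with the aryl TBS ether intact.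

**Step 8 (key step)**
Reactants: 7; 14 (2 equiv)
Product: 15, (2S)-7-[(tert-butyldimethylsilyl)oxy]-2-{4-[(tert-butyldimethylsilyl)oxy]-3,5-bis(3-methylbut-2-en-1-yl)phenyl}-8-(3-methylbut-2-en-1-yl)chroman-4-one
Conditions: Pd(OCOCF3)2 (5 mol%), (R)-t-BuPyOx (6 mol%), NH4PF6 (30 mol%), H2O (5 equiv), ClCH2CH2Cl, 60 °C
Reagents that add atoms: none (aryl from 14; the C3 hydrogen comes from water)
Why: Pd(II)-catalysed asymmetric conjugate addition of an arylboronic acid to a chromone (Hayashi–Miyaura-type 1,4-addition: transmetalation, enantioface-selective carbopalladation of C2=C3, protonolysis of the Pd enolate); the (S)-ligand gives (R)-3-aryl ketones from cyclic enones, which maps onto (2R)-flavanones, so the (R)-ligand is used for 2S, and with no Pd(0)/oxidant cycle the trisubstituted prenyl alkenes are spectators.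

**Step 9**
Reactants: 15
Product: 16, sophoranone, (2S)-7-hydroxy-2-[4-hydroxy-3,5-bis(3-methylbut-2-en-1-yl)phenyl]-8-(3-methylbut-2-en-1-yl)chroman-4-one
Conditions: TBAF/AcOH (1:1, 3 equiv), THF, 0 °C → rt
Reagents that add atoms: none
Why: Fluoride desilylation of both aryl silyl ethers, buffered with AcOH so the medium is neither basic enough for retro-oxa-Michael ring opening (which would racemise C2) nor acidic enough to cyclise the o-prenylphenols to chromans.

## Compound list

1 | 7-hydroxy-4H-chromen-4-one | O=c1ccoc2cc(O)ccc12 | starting material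
2 | 3-chloro-3-methylbut-1-yne | C#CC(C)(C)Cl | starting material
3 | 7-[(2-methylbut-3-yn-2-yl)oxy]-4H-chromen-4-one | C#CC(C)(C)Oc1ccc2c(c1)occc2=O | intermediate
4 | 7-[(2-methylbut-3-en-2-yl)oxy]-4H-chromen-4-one | C=CC(C)(C)Oc1ccc2c(c1)occc2=O | intermediate
5 | 7-hydroxy-8-prenyl-4H-chromen-4-one | CC(C)=CCc1c(O)ccc2c1occc2=O | intermediate
6 | tert-butyldimethylsilyl chloride | CC(C)(C)[Si](C)(C)Cl | starting material
7 | 7-(TBS-oxy)-8-prenyl-4H-chromen-4-one | CC(C)=CCc1c(O[Si](C)(C)C(C)(C)C)ccc2c1occc2=O | intermediate
8 | 4-bromophenol | Oc1ccc(Br)cc1 | starting material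
9 | prenyl bromide | CC(C)=CCBr | starting material
10 | 4-bromo-2,6-diprenylphenol | CC(C)=CCc1cc(Br)cc(CC=C(C)C)c1O | intermediate
11 | 4-bromo-2,6-diprenylphenyl TBS ether | CC(C)=CCc1cc(Br)cc(CC=C(C)C)c1O[Si](C)(C)C(C)(C)C | intermediate
12 | triisopropyl borate | CC(C)OB(OC(C)C)OC(C)C | starting material
13 | water | O | starting material
14 | [4-(TBS-oxy)-3,5-diprenylphenyl]boronic acid | CC(C)=CCc1cc(B(O)O)cc(CC=C(C)C)c1O[Si](C)(C)C(C)(C)C | intermediate
15 | (2S)-7,4′-bis(TBS-oxy)-8,3′,5′-triprenylflavanone | CC(C)=CCc1cc([C@@H]2CC(=O)c3ccc(O[Si](C)(C)C(C)(C)C)c(CC=C(C)C)c3O2)cc(CC=C(C)C)c1O[Si](C)(C)C(C)(C)C | intermediate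
16 | sophoranone | CC(C)=CCc1cc([C@@H]2CC(=O)c3ccc(O)c(CC=C(C)C)c3O2)cc(CC=C(C)C)c1O | target

## Summary

**Total steps:** 9. **Longest linear sequence:** 6 (steps 1–4, 8, 9); the aryl branch is steps 5–7.

**Three steps most likely to fail**

1. **Step 8 (asymmetric conjugate arylation).** The risks are protodeboronation of the electron-rich boronic acid, Pd(II) interference with the three prenyl alkenes, partial loss of the 7-OTBS group (harmless, since it converges on 16), and the sense of induction. I assigned the sense by analogy with the known enone facial preference, so it should be confirmed on the first run by CD: a 2S flavanone shows a positive Cotton effect near 330 nm and a negative one near 290 nm. Fallback: reverse the bond order. Formylate the aryllithium from 11 (DMF), condense with a 2-hydroxy-3-prenyl-4-silyloxyacetophenone to the chalcone, and close the ring by a chiral bifunctional thiourea/cinchona-catalysed oxa-Michael cyclisation.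

2. **Step 5 (one-pot o,o′-di-C-prenylation).** The risks are competing O-prenylation, stalling at the mono-prenyl stage and chroman formation, so the yield will be modest. Fallback: install each prenyl group by the sequence already used in steps 1–3 (O-1,1-dimethylpropargylation, Lindlar reduction, Claisen rearrangement), run twice on 4-bromophenol; the only free ortho position guarantees regiochemistry.

3. **Step 3 (Claisen regioselectivity and over-reaction).** The risks are C6 rearrangement, abnormal-Claisen isomerisation, or cyclisation of the product on prolonged heating. Fallback: run the rearrangement one stage earlier on 2,4-dihydroxyacetophenone 4-O-(1,1-dimethylallyl) ether, where the chelated o-hydroxyketone directs migration to C3. Then build the pyranone afterwards (DMF-DMA enaminone, acid cyclisation) to reach 5.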